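Over 8.0 d, a racemic substrate meets a single-handed free catalyst while a racemization catalyst exchanges the two mirror forms. The question is how far that exchange keeps up.

| flask | left-handed substrate | right-handed substrate | partner | free catalyst | racemization catalyst | remark | time |
|---|---|---|---|---|---|---|---|
| Sunday's | 0.020 M | 0.020 M | 2 equiv (fed, over 8.0 h) | 2 mol% | 5 mol% | run made earlier |  |
| Saturday's | 0.020 M | 0.020 M | 2 equiv (fed, over 8.0 h) | 2 mol% | 20 mol% | run made earlier |  |
| Monday's | 0.010 M | 0.010 M | 2 equiv (fed, over 8.0 h) | 2 mol% | 10 mol% | run made earlier |  |
| flask | 0.020 M | 0.020 M | 2.00 equiv (fed, over 8.0 h) | 2 mol% | 10 mol% |  | 8.0 d |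

| run | time / d | left-handed product / % | right-handed product / % |
|---|---|---|---|
| Sunday's | 0.500 | 13 | 4 |
| Sunday's | 0.833 | 24 | 10 |
| Sunday's | 1.25 | 31 | 13 |
| Sunday's | 2.50 | 39 | 17 |
| Sunday's | 4.00 | 44 | 26 |
| Sunday's | 6.00 | 47 | 32 |
| Saturday's | 0.500 | 13 | 9 |
| Saturday's | 0.833 | 23 | 8 |
| Saturday's | 1.25 | 30 | 15 |
| Saturday's | 2.50 | 41 | 21 |
| Saturday's | 4.00 | 48 | 27 |
| Saturday's | 6.00 | 50 | 29 |
| Monday's | 0.625 | 7 | 1 |
| Monday's | 1.67 | 18 | 3 |
| Monday's | 3.00 | 26 | 11 |
| Monday's | 5.00 | 32 | 15 |
| Monday's | 6.00 | 35 | 17 |

(readings scatter by 2 percentage points)

- free catalyst is single-handed; left-handed substrate and right-handed substrate are mirror images of each other, charged as a racemate, each of them at the stated concentration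
- reactions considered so far: partner + free catalyst + left-handed substrate -> free catalyst + left-handed product; partner + free catalyst + right-handed substrate -> free catalyst + right-handed product; left-handed substrate + racemization catalyst <-> right-handed substrate + racemization catalyst; free catalyst <-> dormant form; 2 racemization catalyst <-> resting dimer; 2 racemization catalyst -> spent catalyst
- an excess is the difference of the two amounts in percent of their sum
- an excess is below zero if the other one leads

1. left-handed product and right-handed product together, in percent of the left-handed substrate and right-handed substrate charged together, at 8.0 d
2. excess of left-handed product over right-handed product in the product at 8.0 d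
3. whether the exchange between left-handed substrate and right-handed substrate keeps pace with the reaction: how far the product's excess at 8.0 d gets from its value without exchange to its value with instant exchange (above 80% keeps pace, below 20% hardly takes part, else lags behind)

Logarithms give the test. Sunday's and Saturday's readings at 1.25 d, pooled, put at 2.87 the log ratio: the ln of the fraction of its own charge still left of the left-handed substrate, over the same ln for the right-handed substrate, here reckoned from the products as if each came from its own charge. With no exchange, and both steps sharing partner and free catalyst, this ratio holds at the selectivity factor. With instant exchange the two substrates stay equal, so the ratio taken on the substrates left falls to 1, while the product's excess stands at 48.3%, from the same reading.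

Turned round, keeping pace would need the substrates' log ratio sinking towards 1 and, in the products that the runs read, an excess near 48.3%. The pooled readings at 6.00 d give an excess of 22.8%, lower than that. Monday's readings at 6.00 d, counted from the products in the same way, give fractions of 0.300 and 0.660, a log ratio of 2.90, which carries the scatter of 2 percentage points. My own reckoning therefore expects no keeping pace, and leaves the other two marks open.

The forecast goes further: “Quadrupling the racemization catalyst changes little, so exchange is weak”. It gives 85% of product, an excess of 20%, and the mark hardly takes part.

The flask gives 83.2% of product, an excess of 26.2%, and the mark lags behind, at 28% of the way, past the 20% line.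

    partner + free catalyst + left-handed substrate → free catalyst + left-handed product (k = 67.3 M⁻² min⁻¹)
    partner + free catalyst + right-handed substrate → free catalyst + right-handed product (k = 23.3 M⁻² min⁻¹)
    left-handed substrate + racemization catalyst ⇌ right-handed substrate + racemization catalyst, rate k3*[racemization catalyst]*[left-handed substrate] forward; the back reaction follows from the equilibrium constant (k = 0.621 M⁻¹ min⁻¹)
    free catalyst ⇌ dormant form (K = 0.330, k = 0.00525 min⁻¹)
    2 racemization catalyst ⇌ resting dimer, settled at all times (K = 23000 M⁻¹)
    2 racemization catalyst → spent catalyst (k = 10.0 M⁻¹ min⁻¹)

At 4.00 d, 87.5% of the racemization catalyst charged stands as spent catalyst. The flask leaves 7.6% of the left-handed substrate's charge and 26% of the right-handed substrate's at 8.00 d, a log ratio of 1.91, below the early reading of 2.87. The neighbour charged with 0.800 equiv of partner leaves 53% of the left-handed substrate's charge and 69% of the right-handed substrate's, a log ratio of 1.71.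

(The earlier runs and the new flask were generated by integration with constants of no real substance, noise included.)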